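**Retrosynthetic overview**
1. Target 17 ⇐ bis-MOM hydroquinone 14: the quinone is carried as a protected hydroquinone and unmasked last.
2. 14 ⇐ bis-alkyne 11 + 2 × 2-iodoaniline 12: both indole rings are built at once by a double Larock heteroannulation. The 1,1-dimethylallyl groups arrive on the alkyne, so there is no indole–quinone coupling and no indole prenylation.
3. 11 ⇐ dibromide 6 + 2 × enyne 9 by double Sonogashira coupling.
4. 6 ⇐ bromanil 1 (central ring bought); 9 ⇐ 2,2-dimethylbut-3-en-1-ol 7 by oxidation and Seyferth–Gilbert homologation.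
5. Ring order: the central six-membered ring is present from the start; the two pyrrole rings are formed together in step 7.

Assumption: the target is achiral as drawn (no stereocentre, no stereogenic double bond), so the given SMILES is taken as the full structure; rotation about the two indole–quinone bonds is unspecified and is not controlled.

**Route**

Step 1
Reactants: 1 tetrabromo-1,4-benzoquinone (bromanil)
Product: 3 2,5-dibromo-3,6-dimethoxy-1,4-benzoquinone, via tribromo-methoxyquinone 2 (not isolated)
Conditions: NaOMe (2.0 equiv), MeOH, 0 °C to rt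
Reagents that add atoms: sodium methoxide, C[O-].[Na+]
Why: Addition–elimination (vinylogous acyl substitution) of methoxide on the haloquinone, where the first methoxy group deactivates its own vinylogous-ester arm so the second substitution goes to the para-related carbon, as with chloranil.

Step 2
Reactants: 3 2,5-dibromo-3,6-dimethoxy-1,4-benzoquinone
Product: 4 2,5-dibromo-3,6-dimethoxybenzene-1,4-diol
Conditions: Na2S2O4, EtOAc/H2O, rt
Reagents that add atoms: none
Why: Two-electron dithionite reduction of a quinone to its hydroquinone, which leaves aryl bromides and methyl ethers untouched.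

Step 3
Reactants: 4 2,5-dibromo-3,6-dimethoxybenzene-1,4-diol
Product: 6 1,4-dibromo-2,5-dimethoxy-3,6-bis(methoxymethoxy)benzene, via mono-MOM ether 5 (not isolated)
Conditions: NaH (2.4 equiv), MOMCl (2.4 equiv), THF/DMF, 0 °C to rt, under Ar
Reagents that add atoms: chloromethyl methyl ether (MOMCl), COCCl
Why: Williamson-type O-alkylation of the bis-phenoxide, run under argon so the electron-rich dianion is not re-oxidised, gives a mask that survives basic palladium chemistry and distinguishes the future carbonyl oxygens from the two methoxy groups.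

Step 4
Reactants: 7 2,2-dimethylbut-3-en-1-ol
Product: 8 2,2-dimethylbut-3-enal
Conditions: TEMPO (10 mol%), PhI(OAc)2 (1.1 equiv), CH2Cl2, rt; NaHCO3 wash, used as a dried concentrate
Reagents that add atoms: none
Why: Oxoammonium (TEMPO) oxidation of a primary neopentyl-type alcohol stops at the aldehyde, which has no α-hydrogen and cannot enolise or isomerise.

Step 5
Reactants: 8 2,2-dimethylbut-3-enal
Product: 9 3,3-dimethylpent-4-en-1-yne
Conditions: dimethyl (1-diazo-2-oxopropyl)phosphonate (1.3 equiv), K2CO3 (2 equiv), MeOH, 0 °C to rt; pentane extraction, distillation through a short column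
Reagents that add atoms: dimethyl (1-diazo-2-oxopropyl)phosphonate, CC(=O)C(=[N+]=[N-])P(=O)(OC)OC
Why: Seyferth–Gilbert homologation in the Ohira–Bestmann variant adds one carbon to a non-enolisable aldehyde, and the skipped enyne has no propargylic hydrogen so it cannot isomerise to an allene under the base.

Step 6
Reactants: 6 1,4-dibromo-2,5-dimethoxy-3,6-bis(methoxymethoxy)benzene; 9 3,3-dimethylpent-4-en-1-yne (3 equiv)
Product: 11 1,4-bis(3,3-dimethylpent-4-en-1-yn-1-yl)-2,5-dimethoxy-3,6-bis(methoxymethoxy)benzene, via mono-alkynyl bromide 10 (not isolated)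
Conditions: PdCl2(MeCN)2 (6 mol%), XPhos (18 mol%), Cs2CO3 (5 equiv), MeCN, 85 °C, sealed tube
Reagents that add atoms: none
Why: Copper-free Sonogashira coupling with a bulky biarylphosphine lets zerovalent palladium insert into the electron-rich, di-ortho-substituted aryl bromide and avoids Glaser dimerisation of the alkyne.

Step 7
Reactants: 11 1,4-bis(3,3-dimethylpent-4-en-1-yn-1-yl)-2,5-dimethoxy-3,6-bis(methoxymethoxy)benzene; 12 2-iodoaniline (2.3 equiv)
Product: 14 3,3'-[2,5-dimethoxy-3,6-bis(methoxymethoxy)-1,4-phenylene]bis[2-(2-methylbut-3-en-2-yl)-1H-indole], via mono-indole 13 (not isolated)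
Conditions: Pd(OAc)2 (10 mol%), LiCl (2 equiv), K2CO3 (6 equiv), DMF, 100 °C
Reagents that add atoms: none
Why: Larock heteroannulation, in which syn-carbopalladation by the anilinyl–palladium iodide puts palladium on the alkyne carbon bearing the bulkier quaternary C(CH3)2CH=CH2 group (as tert-alkyl and tertiary-carbinol alkynes do against aryl), so that C–N reductive elimination places the dimethylallyl group at C2 and the central arene at C3 of each indole, with alkyne insertion outpacing Heck reaction of the hindered vinyl groups.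

Step 8
Reactants: 14 3,3'-[2,5-dimethoxy-3,6-bis(methoxymethoxy)-1,4-phenylene]bis[2-(2-methylbut-3-en-2-yl)-1H-indole]
Product: 17 2,5-bis[2-(2-methylbut-3-en-2-yl)-1H-indol-3-yl]-3,6-dimethoxy-1,4-benzoquinone, via mono-MOM hydroquinone 15 (not isolated), via hydroquinone 16 (not isolated)
Conditions: HCl (1.25 M in MeOH), THF, 40 °C; then Ag2O, MgSO4, Et2O, rt
Reagents that add atoms: none
Why: Acid-catalysed transacetalisation removes the two aryl MOM ethers (methanol as solvent leaves the vinylogous-ester methoxy groups unchanged), and the very electron-rich hydroquinone is then oxidised to the quinone by Ag2O without touching the indoles or the terminal alkenes.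

**Compound list**
1 | tetrabromo-1,4-benzoquinone (bromanil) | O=C1C(Br)=C(Br)C(=O)C(Br)=C1Br | starting material
2 | 2,3,5-tribromo-6-methoxy-1,4-benzoquinone | COC1=C(Br)C(=O)C(Br)=C(Br)C1=O | intermediate
3 | 2,5-dibromo-3,6-dimethoxy-1,4-benzoquinone | COC1=C(Br)C(=O)C(OC)=C(Br)C1=O | intermediate
4 | 2,5-dibromo-3,6-dimethoxybenzene-1,4-diol | COc1c(Br)c(O)c(OC)c(Br)c1O | intermediate
5 | 2,5-dibromo-3,6-dimethoxy-4-(methoxymethoxy)phenol | COCOc1c(Br)c(OC)c(O)c(Br)c1OC | intermediate
6 | 1,4-dibromo-2,5-dimethoxy-3,6-bis(methoxymethoxy)benzene | COCOc1c(Br)c(OC)c(OCOC)c(Br)c1OC | intermediate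
7 | 2,2-dimethylbut-3-en-1-ol | C=CC(C)(C)CO | starting material
8 | 2,2-dimethylbut-3-enal | C=CC(C)(C)C=O | intermediate
9 | 3,3-dimethylpent-4-en-1-yne | C=CC(C)(C)C#C | intermediate
10 | 1-bromo-4-(3,3-dimethylpent-4-en-1-yn-1-yl)-2,5-dimethoxy-3,6-bis(methoxymethoxy)benzene | COCOc1c(Br)c(OC)c(OCOC)c(C#CC(C)(C)C=C)c1OC | intermediate
11 | 1,4-bis(3,3-dimethylpent-4-en-1-yn-1-yl)-2,5-dimethoxy-3,6-bis(methoxymethoxy)benzene | COCOc1c(C#CC(C)(C)C=C)c(OC)c(OCOC)c(C#CC(C)(C)C=C)c1OC | intermediate
12 | 2-iodoaniline | Nc1ccccc1I | starting material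
13 | 3-[4-(3,3-dimethylpent-4-en-1-yn-1-yl)-2,5-dimethoxy-3,6-bis(methoxymethoxy)phenyl]-2-(2-methylbut-3-en-2-yl)-1H-indole | COCOc1c(C#CC(C)(C)C=C)c(OC)c(OCOC)c(-c2c(C(C)(C)C=C)[nH]c3ccccc23)c1OC | intermediate
14 | 3,3'-[2,5-dimethoxy-3,6-bis(methoxymethoxy)-1,4-phenylene]bis[2-(2-methylbut-3-en-2-yl)-1H-indole] | COCOc1c(-c2c(C(C)(C)C=C)[nH]c3ccccc23)c(OC)c(OCOC)c(-c2c(C(C)(C)C=C)[nH]c3ccccc23)c1OC | intermediate
15 | 2,5-bis[2-(2-methylbut-3-en-2-yl)-1H-indol-3-yl]-3,6-dimethoxy-4-(methoxymethoxy)phenol | COCOc1c(-c2c(C(C)(C)C=C)[nH]c3ccccc23)c(OC)c(O)c(-c2c(C(C)(C)C=C)[nH]c3ccccc23)c1OC | intermediate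
16 | 2,5-bis[2-(2-methylbut-3-en-2-yl)-1H-indol-3-yl]-3,6-dimethoxybenzene-1,4-diol | COc1c(-c2c(C(C)(C)C=C)[nH]c3ccccc23)c(O)c(OC)c(-c2c(C(C)(C)C=C)[nH]c3ccccc23)c1O | intermediate
17 | 2,5-bis[2-(2-methylbut-3-en-2-yl)-1H-indol-3-yl]-3,6-dimethoxy-1,4-benzoquinone (CNP0331285.0) | C=CC(C)(C)c1[nH]c2ccccc2c1C1=C(OC)C(=O)C(c2c(C(C)(C)C=C)[nH]c3ccccc23)=C(OC)C1=O | target

**Totals**
Total step count: 8.
Longest linear sequence: 6 steps (steps 1, 2, 3, 6, 7, 8 from bromanil); the alkyne branch (steps 4, 5) joins at step 6.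

**Three steps most likely to fail**

Step 7 (double Larock annulation). The risks are the wrong orientation of insertion against the di-ortho-substituted arene, Heck arylation of the vinyl groups, and stalling after one annulation. The fallback is a Cacchi aminopalladation–reductive elimination, in which connectivity rather than sterics fixes the regiochemistry. It sets out from 12 and rejoins the route at 14, bypassing steps 6 and 7. Copper-free Sonogashira coupling of 12 with 9 (PdCl2(MeCN)2, XPhos, Cs2CO3, MeCN, 60 °C) gives 2-(3,3-dimethylpent-4-en-1-yn-1-yl)aniline F1. Trifluoroacetic anhydride and pyridine in CH2Cl2 at 0 °C convert it into N-[2-(3,3-dimethylpent-4-en-1-yn-1-yl)phenyl]-2,2,2-trifluoroacetamide F2. F2 (2.3 equiv) is then heated with dibromide 6 (Pd2(dba)3, XPhos, Cs2CO3, MeCN, 100 °C). Each arylpalladium bromide formed from 6 activates an alkyne for 5-endo attack by the amide nitrogen and then reductively eliminates, which puts the central arene on C3. The reaction passes through 3-[4-bromo-2,5-dimethoxy-3,6-bis(methoxymethoxy)phenyl]-2-(2-methylbut-3-en-2-yl)-1H-indole F3, and the trifluoroacetyl groups are lost in the same pot, giving 14.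

Step 6 (double Sonogashira on a hindered, electron-rich dibromide with a volatile alkyne). The risks are slow coupling, alkyne loss or oligomerisation at 85 °C, and mono-coupling only. The fallback replaces the base-mediated alkyne activation by a preformed organozinc (Negishi alkynylation). It sets out from 9 and rejoins at 11. Enyne 9 is deprotonated with n-BuLi (THF, −78 °C) to lithium 3,3-dimethylpent-4-en-1-yn-1-ide F4. ZnCl2 transmetalates it to chloro(3,3-dimethylpent-4-en-1-yn-1-yl)zinc F5, which is coupled with 6 using Pd[P(t-Bu)3]2 in THF at 50–60 °C, through 10, to give 11.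

Step 5 (Seyferth–Gilbert homologation of a hindered aldehyde to a C7 hydrocarbon boiling near 70 °C). The main risk is loss of material on isolation from methanol. The fallback avoids isolating 9 altogether. It sets out from 8 and rejoins at 11. Corey–Fuchs olefination of 8 (CBr4, PPh3, CH2Cl2, 0 °C) gives the non-volatile 1,1-dibromo-3,3-dimethylpenta-1,4-diene F6. n-BuLi (2.1 equiv, THF, −78 °C) converts it by bromine–lithium exchange and rearrangement directly into lithium 3,3-dimethylpent-4-en-1-yn-1-ide F4. ZnCl2 gives chloro(3,3-dimethylpent-4-en-1-yn-1-yl)zinc F5, which is coupled in the same flask with 6 (Pd[P(t-Bu)3]2, THF, 50–60 °C) to give 11.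

**Further compounds**
F1 | step 7 | 2-(3,3-dimethylpent-4-en-1-yn-1-yl)aniline | Nc1ccccc1C#CC(C)(C)C=C
F2 | step 7 | N-[2-(3,3-dimethylpent-4-en-1-yn-1-yl)phenyl]-2,2,2-trifluoroacetamide | O=C(Nc1ccccc1C#CC(C)(C)C=C)C(F)(F)F
F3 | step 7 | 3-[4-bromo-2,5-dimethoxy-3,6-bis(methoxymethoxy)phenyl]-2-(2-methylbut-3-en-2-yl)-1H-indole | COCOc1c(Br)c(OC)c(OCOC)c(-c2c(C(C)(C)C=C)[nH]c3ccccc23)c1OC
F4 | step 6 | lithium 3,3-dimethylpent-4-en-1-yn-1-ide | [Li]C#CC(C)(C)C=C
F5 | step 6 | chloro(3,3-dimethylpent-4-en-1-yn-1-yl)zinc | Cl[Zn]C#CC(C)(C)C=C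
F6 | step 5 | 1,1-dibromo-3,3-dimethylpenta-1,4-diene | C=CC(C)(C)C=C(Br)Br
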